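A direct plan would keep ring B as benzyl olivetolate A1, acylate its 4-hydroxyl to the but-2-ynoate A2, build ring A on the triple bond by Diels–Alder benzannulation with the bis(silyl) vinylketene acetal A3, and hydrogenolyse the benzyl depside A4. Its weakest steps would be:
- the cycloaddition–aromatisation: a β-methyl ynoate would be a sluggish dienophile, the fragile diene would have to survive about 120 °C, and the orientation would rest on polarisation alone;
- the three-step making of that diene: γ-deprotonation of a silyl ester would compete with C-silylation, and the steps would add no complexity to the target;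
- the benzyl ester put on and taken off ring B: two steps of pure masking.

**Strategy.** The route cuts the aryl C4–O bond of ring B, not a ring A bond: the carboxylate oxygen of a ring A acid is joined to C4 of a ring B boronic acid by Cu(OTf)2-mediated Chan–Lam O-arylation, so the ring A carbonyl, shielded by its C2 oxygen and C6 methyl, is never attacked. Ring B enters without its C4 oxygen: an aryne three-component coupling sets pentyl (C6) and carboxyl (C1) beside the C2 methoxyl, and sterically governed C–H borylation marks C4, the only C–H without an ortho neighbour. No cycloaddition and no diene remain, the carboxyl mask arrives within the aryne step, and one boron trichloride treatment frees both phenols and the acid.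

Key step: step 3

Assumption: n-pentyllithium is taken as the commercial solution in heptane; otherwise it would be made from 1-chloropentane and lithium metal and titrated.

**Route**

Step 1
Reactants: 1 3-chloroanisole; 2 n-pentyllithium; 3 di-tert-butyl dicarbonate
Product: 7 tert-butyl 2-methoxy-6-pentylbenzoate, via 2-chloro-6-methoxyphenyllithium 4 (not isolated), via 3-methoxybenzyne 5 (not isolated), via 2-methoxy-6-pentylphenyllithium 6 (not isolated)
Conditions: 2 (2.6 equiv), THF, −78 °C, then −78 → −10 °C; 3 (3 equiv), −78 °C → rt
Reagents that add atoms: none
Why: Ortho-lithiation between chlorine and methoxyl, loss of LiCl to the aryne, carbolithiation and acylation of the new aryllithium by the dicarbonate make up an aryne three-component coupling, in which the methoxyl beside the triple bond sends the pentyl group to the distal aryne carbon because the carbanion then develops next to the inductively withdrawing, lithium-binding oxygen, so that the ester ends up between methoxyl and pentyl, and the hindered tert-butyl ester resists the surplus organolithium.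

Step 2
Reactants: 7 tert-butyl 2-methoxy-6-pentylbenzoate
Product: 9 [4-(tert-butoxycarbonyl)-3-methoxy-5-pentylphenyl]boronic acid, via pinacol boronate 8 (not isolated)
Conditions: [Ir(OMe)(cod)]2 (1.5 mol%), 4,4′-di-tert-butyl-2,2′-bipyridine (3 mol%), B2pin2 (0.7 equiv), THF, 80 °C; then NaIO4 (3 equiv), THF/H2O, rt; 1 M HCl, rt
Reagents that add atoms: bis(pinacolato)diboron, CC1(C)OB(OC1(C)C)B1OC(C)(C)C(C)(C)O1; water, O
Why: Aromatic C–H borylation with the [Ir(OMe)(cod)]2/bipyridine catalyst is ruled by sterics, so of the three ring C–H bonds of 7 only C4–H, the one with no ortho substituent, should be borylated, and periodate then cleaves the pinacol ester to the boronic acid without harming the tert-butyl ester.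

Step 3
Reactants: 9 [4-(tert-butoxycarbonyl)-3-methoxy-5-pentylphenyl]boronic acid; 10 2,4-dimethoxy-6-methylbenzoic acid
Product: 11 tert-butyl 4-[(2,4-dimethoxy-6-methylbenzoyl)oxy]-2-methoxy-6-pentylbenzoate
Conditions: Cu(OTf)2 (0.5 equiv), pyridine (3 equiv), 4 Å molecular sieves, EtOAc, 50 °C, dry air; 9 (1.5 equiv)
Reagents that add atoms: none
Why: Pyridine deprotonates 10 and the carboxylate binds divalent copper, the aryl group of 9 passes from boron to copper, a second divalent copper oxidises this aryl copper carboxylate to the trivalent state, and reductive elimination forms the C4–O bond, after which air returns monovalent copper to the divalent state. The closest known reaction type is the Chan–Lam O-arylation of carboxylic acids with arylboronic acids to phenolic esters, run here with the non-transferable triflate counter-ion and a pyridine buffer so that no free triflic acid can cleave the tert-butyl ester. No ring is closed and no stereocentre is formed. The step needs C–O coupling to outrun protodeboronation, homocoupling and oxidative hydroxylation of 9, which the excess of 9, the sieves and the absence of any other O–H or N–H nucleophile (all phenols are methyl ethers) should secure. Steric hindrance is bypassed by the polarity of the disconnection: the bond is made between the exposed carboxylate oxygen and C4 of ring B, flanked only by C3–H and C5–H, while the carbonyl carbon between the C2 methoxyl and the C6 methyl of ring A is never a reaction centre.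

Step 4
Reactants: 11 tert-butyl 4-[(2,4-dimethoxy-6-methylbenzoyl)oxy]-2-methoxy-6-pentylbenzoate
Product: 12 2-hydroxy-4-[(2-hydroxy-4-methoxy-6-methylbenzoyl)oxy]-6-pentylbenzoic acid
Conditions: BCl3 (1 M in CH2Cl2, 6 equiv), CH2Cl2, −78 → 0 °C; then H2O, 0 °C
Reagents that add atoms: none
Why: In this Lewis acid dealkylation BCl3 ionises the tert-butyl ester and, held in six-membered chelates by the two carbonyl groups, cleaves only the methyl ethers ortho to them (ring A C2 and ring B C2), whereas the unchelated C4 methoxyl of ring A and the aryl ester linkage should survive at or below 0 °C.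

**Compound list**
1 | 3-chloroanisole (1-chloro-3-methoxybenzene) | COc1cccc(Cl)c1 | starting material
2 | n-pentyllithium | [Li]CCCCC | starting material
3 | di-tert-butyl dicarbonate | CC(C)(C)OC(=O)OC(=O)OC(C)(C)C | starting material
4 | 2-chloro-6-methoxyphenyllithium (formed in the flask in step 1) | [Li]c1c(Cl)cccc1OC | intermediate
5 | 3-methoxybenzyne (formed in the flask in step 1) | COC1=CC=CC#C1 | intermediate
6 | 2-methoxy-6-pentylphenyllithium (formed in the flask in step 1) | [Li]c1c(CCCCC)cccc1OC | intermediate
7 | tert-butyl 2-methoxy-6-pentylbenzoate | CCCCCc1cccc(OC)c1C(=O)OC(C)(C)C | intermediate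
8 | tert-butyl 2-methoxy-6-pentyl-4-(4,4,5,5-tetramethyl-1,3,2-dioxaborolan-2-yl)benzoate (formed in the flask in step 2) | CCCCCc1cc(B2OC(C)(C)C(C)(C)O2)cc(OC)c1C(=O)OC(C)(C)C | intermediate
9 | [4-(tert-butoxycarbonyl)-3-methoxy-5-pentylphenyl]boronic acid | CCCCCc1cc(B(O)O)cc(OC)c1C(=O)OC(C)(C)C | intermediate
10 | 2,4-dimethoxy-6-methylbenzoic acid | COc1cc(C)c(C(=O)O)c(OC)c1 | starting material
11 | tert-butyl 4-[(2,4-dimethoxy-6-methylbenzoyl)oxy]-2-methoxy-6-pentylbenzoate | CCCCCc1cc(OC(=O)c2c(C)cc(OC)cc2OC)cc(OC)c1C(=O)OC(C)(C)C | intermediate
12 | 2-hydroxy-4-[(2-hydroxy-4-methoxy-6-methylbenzoyl)oxy]-6-pentylbenzoic acid | CCCCCc1cc(OC(=O)c2c(C)cc(OC)cc2O)cc(O)c1C(=O)O | target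

**Count and risks**
Total steps: 4. Longest linear sequence: 4 steps (1 → 7 → 9 → 11 → 12).

Steps most likely to fail:

1. Step 3 (key step). The carboxylate transfer may be outrun by protodeboronation, homocoupling or oxidative hydroxylation of the boronic acid, or the pyridine buffer may slow the copper turnover. The fallback sets out from 9 and returns at 11, and reverses the polarity of the ester formation to an ordinary acyl transfer. Oxidation of 9 (H2O2, NaHCO3, THF/H2O, 0 °C) would give tert-butyl 4-hydroxy-2-methoxy-6-pentylbenzoate F1. Acid 10 would be converted by oxalyl chloride and catalytic DMF into 2,4-dimethoxy-6-methylbenzoyl chloride F2. The sodium phenoxide of F1 (NaH, THF) would then be acylated by F2 to give 11.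

2. Step 1. The aryllithiums 4 and 6 may add to aryne 5 in competition with pentyllithium, which would lead to biaryls, and surplus pentyllithium may consume the dicarbonate. The fallback sets out from 1 and returns at 7 without any aryne. Lithiation of 1 with s-BuLi (THF, −78 °C) and a quench with 3 at that temperature, before LiCl can be lost, would give tert-butyl 2-chloro-6-methoxybenzoate F3. Its ester-activated C–Cl bond would then be coupled with commercial pentylmagnesium bromide F4 under Fe(acac)3 catalysis (THF/NMP, 0 °C, Kumada-type coupling) to give 7.

3. Step 4. Dealkylation may stall at the C2 methyl ether of ring A, whose aryl ester carbonyl is twisted out of the ring plane and binds boron weakly. Forcing it may open the depside linkage through the acylium ion of the electron-rich ring A, or let the tert-butyl cation alkylate ring A. The fallback sets out from 9 and returns at 12. Compound 9 would be coupled under the conditions of step 3 with commercial everninic acid F5 (2-hydroxy-4-methoxy-6-methylbenzoic acid), whose hydroxyl is held in a hydrogen bond to the carboxyl, to give tert-butyl 4-[(2-hydroxy-4-methoxy-6-methylbenzoyl)oxy]-2-methoxy-6-pentylbenzoate F6. BCl3 at −78 °C would then have to remove only the tert-butyl group and the carboxyl-chelated methyl ether of ring B, so that ring A never carries an ether that must be cleaved.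

**Further compounds**
F1 | step 3 | tert-butyl 4-hydroxy-2-methoxy-6-pentylbenzoate | CCCCCc1cc(O)cc(OC)c1C(=O)OC(C)(C)C
F2 | step 3 | 2,4-dimethoxy-6-methylbenzoyl chloride | COc1cc(C)c(C(=O)Cl)c(OC)c1
F3 | step 1 | tert-butyl 2-chloro-6-methoxybenzoate | COc1cccc(Cl)c1C(=O)OC(C)(C)C
F4 | step 1 | pentylmagnesium bromide | CCCCC[Mg]Br
F5 | step 4 | everninic acid (2-hydroxy-4-methoxy-6-methylbenzoic acid) | COc1cc(C)c(C(=O)O)c(O)c1
F6 | step 4 | tert-butyl 4-[(2-hydroxy-4-methoxy-6-methylbenzoyl)oxy]-2-methoxy-6-pentylbenzoate | CCCCCc1cc(OC(=O)c2c(C)cc(OC)cc2O)cc(OC)c1C(=O)OC(C)(C)C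
A1 | direct plan | benzyl 2,4-dihydroxy-6-pentylbenzoate | CCCCCc1cc(O)cc(O)c1C(=O)OCc1ccccc1
A2 | direct plan | benzyl 4-(but-2-ynoyloxy)-2-hydroxy-6-pentylbenzoate | CC#CC(=O)Oc1cc(CCCCC)c(C(=O)OCc2ccccc2)c(O)c1
A3 | direct plan | 3-methoxy-1,1-bis(trimethylsilyloxy)buta-1,3-diene | C=C(OC)C=C(O[Si](C)(C)C)O[Si](C)(C)C
A4 | direct plan | benzyl 2-hydroxy-4-[(2-hydroxy-4-methoxy-6-methylbenzoyl)oxy]-6-pentylbenzoate | COc1cc(C)c(C(=O)Oc2cc(CCCCC)c(C(=O)OCc3ccccc3)c(O)c2)c(O)c1
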